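**Retrosynthetic overview**

1. Ring D, the pyran ring of the chromene bonded to the stereocentre, is disconnected last. Its O1–C2(CH3)2–C3H=C4H segment is a ring-opened 3,3-dimethylcyclopropene, joined to benzene ring C through O1 (on C8a) and C4 (on C4a) by a rhodium-catalysed C–H activation/strain-release [3+3] annulation of an N-aryloxyacetamide.
2. Enabling feature: in ring C the oxygen-bearing C8a has two ortho C–H bonds, but C8–H is wedged between O1 and the C7 methoxy group, so only C4a–H is open. The quaternary C2 with its two methyl groups maps onto C3 of the symmetric cyclopropene, and the N–O bond supplies the chromene oxidation level.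
3. The N-aryloxyacetamide comes from a phenol. Its (S) stereocentre and E alkene come from a stereospecific palladium-catalysed Suzuki–Miyaura coupling of an (R)-allylic methyl carbonate (Heck enone, then CBS reduction) with an arylboronic acid, which runs with inversion.
4. Both benzene rings (A and C) are bought as 4-bromo-3-methoxyphenol. Ring order: pyran ring B first (propargyl Claisen cascade, step 2), pyran ring D last (step 13).

Key step: step 13

**Route**

Step 1
Reactants: 1 4-bromo-3-methoxyphenol; 2 3-chloro-3-methylbut-1-yne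
Product: 3 1-bromo-2-methoxy-4-[(2-methylbut-3-yn-2-yl)oxy]benzene
Conditions: K2CO3, KI (cat.), acetone, reflux
Reagents that add atoms: none
Why: Williamson-type O-alkylation of the phenoxide by the tertiary propargylic chloride is the standard way to aryl 1,1-dimethylpropargyl ethers, and the aryl bromide and methyl ether are inert to K2CO3.

Step 2
Reactants: 3 1-bromo-2-methoxy-4-[(2-methylbut-3-yn-2-yl)oxy]benzene
Product: 6 6-bromo-7-methoxy-2,2-dimethyl-2H-chromene, via allenyl dienone 4 (not isolated), via o-quinone methide 5 (not isolated)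
Conditions: N,N-diethylaniline, 180 °C
Reagents that add atoms: none
Why: The aromatic propargyl Claisen rearrangement should deliver the allenyl group to the open ortho carbon (para to OMe) rather than to the carbon wedged between the two oxygens, and the hydrogen shift and oxa-6π electrocyclisation that follow close pyran ring B in the classical thermal chromene synthesis.

Step 3
Reactants: 6 6-bromo-7-methoxy-2,2-dimethyl-2H-chromene; 7 but-3-en-2-one
Product: 8 (3E)-4-(7-methoxy-2,2-dimethyl-2H-chromen-6-yl)but-3-en-2-one
Conditions: Pd(OAc)2 (cat.), P(o-tol)3 (cat.), Et3N, DMF, 100 °C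
Reagents that add atoms: none
Why: Mizoroki–Heck reaction of the aryl bromide with the electron-poor terminal alkene, in which syn insertion and syn β-hydride elimination should give the E enone while the hindered cis-disubstituted chromene alkene does not compete.

Step 4
Reactants: 8 (3E)-4-(7-methoxy-2,2-dimethyl-2H-chromen-6-yl)but-3-en-2-one
Product: 9 (2R,3E)-4-(7-methoxy-2,2-dimethyl-2H-chromen-6-yl)but-3-en-2-ol
Conditions: (S)-2-methyl-CBS-oxazaborolidine (cat.), catecholborane, toluene, −78 °C
Reagents that add atoms: none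
Why: Corey–Bakshi–Shibata reduction, in which the oxazaborolidine binds the ketone anti to the larger styryl group and should direct 1,2-hydride delivery from catecholborane to the face that gives the (R) carbinol, the centre that is later transferred to the target.

Step 5
Reactants: 9 (2R,3E)-4-(7-methoxy-2,2-dimethyl-2H-chromen-6-yl)but-3-en-2-ol
Product: 10 methyl (2R,3E)-4-(7-methoxy-2,2-dimethyl-2H-chromen-6-yl)but-3-en-2-yl carbonate
Conditions: ClCO2Me, pyridine, CH2Cl2, 0 °C
Reagents that add atoms: methyl chloroformate, COC(Cl)=O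
Why: Acylation of the secondary alcohol at oxygen leaves the C–O bond and hence the (R) configuration untouched and installs the methyl carbonate, a leaving group that zerovalent palladium ionises readily and that supplies its own methoxide base on loss of carbon dioxide.

Step 6
Reactants: 1 4-bromo-3-methoxyphenol
Product: 11 (4-bromo-3-methoxyphenoxy)tri(propan-2-yl)silane
Conditions: TIPSCl, imidazole, DMF, rt
Reagents that add atoms: chlorotri(propan-2-yl)silane, CC(C)[Si](Cl)(C(C)C)C(C)C
Why: Silylation of the phenol gives a triisopropylsilyl ether that should survive butyllithium and the neutral coupling of step 8 and can later be removed with fluoride under conditions harmless to the alkenes.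

Step 7
Reactants: 11 (4-bromo-3-methoxyphenoxy)tri(propan-2-yl)silane
Product: 14 {2-methoxy-4-[tri(propan-2-yl)silyloxy]phenyl}boronic acid, via aryllithium 12 (not isolated), via lithium triisopropoxyborate 13 (not isolated)
Conditions: n-BuLi, THF, −78 °C; B(OiPr)3, −78 °C to rt; then 1 M HCl, 0 °C
Reagents that add atoms: triisopropyl borate, CC(C)OB(OC(C)C)OC(C)C; water, O
Why: Bromine–lithium exchange, capture of the aryllithium by the trialkyl borate as its ate complex and brief cold acidic hydrolysis is the standard sequence to an arylboronic acid, and the aryl silyl ether should tolerate the short exposure to dilute acid.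

Step 8
Reactants: 10 methyl (2R,3E)-4-(7-methoxy-2,2-dimethyl-2H-chromen-6-yl)but-3-en-2-yl carbonate; 14 {2-methoxy-4-[tri(propan-2-yl)silyloxy]phenyl}boronic acid
Product: 15 {3-methoxy-4-[(2S,3E)-4-(7-methoxy-2,2-dimethyl-2H-chromen-6-yl)but-3-en-2-yl]phenoxy}tri(propan-2-yl)silane
Conditions: Pd2(dba)3 (cat.), PPh3 (cat.), THF, rt, no added base
Reagents that add atoms: none
Why: Stereospecific palladium-catalysed Suzuki–Miyaura allyl–aryl coupling of a 1,3-disubstituted secondary allylic carbonate with an arylboronic acid, in which zerovalent palladium should ionise the carbonate anti to the leaving group to an unsymmetrical syn,syn-π-allylpalladium methoxide that cannot reach its enantiomer by π–σ–π isomerisation, the methoxide should trigger transmetalation of the boronic acid, and reductive elimination from the metal face at the methyl-bearing terminus (keeping the styrene conjugation and the E geometry) should give the (S) centre by net inversion of the (R) carbonate, the cyclic tertiary allyl aryl ether of the chromene being far less prone to ionisation than the carbonate.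

Step 9
Reactants: 15 {3-methoxy-4-[(2S,3E)-4-(7-methoxy-2,2-dimethyl-2H-chromen-6-yl)but-3-en-2-yl]phenoxy}tri(propan-2-yl)silane
Product: 16 3-methoxy-4-[(2S,3E)-4-(7-methoxy-2,2-dimethyl-2H-chromen-6-yl)but-3-en-2-yl]phenol
Conditions: TBAF, AcOH, THF, 0 °C to rt
Reagents that add atoms: none
Why: Fluoride-induced cleavage of the aryl silyl ether (driven by Si–F bond formation), buffered with acetic acid so that the electron-rich phenoxide is protonated at once, should touch neither the stereocentre nor the alkenes.

Step 10
Reactants: 16 3-methoxy-4-[(2S,3E)-4-(7-methoxy-2,2-dimethyl-2H-chromen-6-yl)but-3-en-2-yl]phenol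
Product: 18 N-{3-methoxy-4-[(2S,3E)-4-(7-methoxy-2,2-dimethyl-2H-chromen-6-yl)but-3-en-2-yl]phenoxy}acetamide, via aryloxyamine 17 (not isolated)
Conditions: KOtBu (1 equiv), DMF, 0 °C; O-(2,4-dinitrophenyl)hydroxylamine, 0 °C to rt; then Ac2O, 0 °C
Reagents that add atoms: O-(2,4-dinitrophenyl)hydroxylamine, NOc1ccc(cc1[N+](=O)[O-])[N+](=O)[O-]; acetic anhydride, CC(=O)OC(C)=O
Why: Electrophilic amination of the potassium phenoxide at oxygen (substitution at nitrogen with 2,4-dinitrophenoxide as leaving group) followed by N-acetylation in the same flask should give the N-aryloxyacetamide without handling the labile aryloxyamine.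

Step 11
Reactants: 19 3-methylbut-2-enal
Product: 20 4-methyl-N'-[(1E)-3-methylbut-2-en-1-ylidene]benzenesulfonohydrazide
Conditions: TsNHNH2, MeOH, rt
Reagents that add atoms: 4-methylbenzenesulfonohydrazide, Cc1ccc(cc1)S(=O)(=O)NN
Why: Condensation of the aldehyde with the sulfonyl hydrazide gives the tosylhydrazone, which should form as the E isomer for steric reasons.

Step 12
Reactants: 20 4-methyl-N'-[(1E)-3-methylbut-2-en-1-ylidene]benzenesulfonohydrazide
Product: 22 3,3-dimethylcyclopropene, via diazoalkene 21 (not isolated)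
Conditions: NaOMe, MeOH, then evaporation; diglyme, 160 °C, product swept with N2 into a −78 °C trap
Reagents that add atoms: none
Why: Bamford–Stevens reaction, in which base-induced loss of sulfinate gives the vinyl diazoalkane, which loses dinitrogen thermally to a vinylcarbene that closes to the cyclopropene (an established way to 3,3-dialkylcyclopropenes), the volatile product leaving the hot mixture as it forms.

Step 13
Reactants: 18 N-{3-methoxy-4-[(2S,3E)-4-(7-methoxy-2,2-dimethyl-2H-chromen-6-yl)but-3-en-2-yl]phenoxy}acetamide; 22 3,3-dimethylcyclopropene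
Product: 23 6-[(1E,3S)-3-(7-methoxy-2,2-dimethyl-2H-chromen-6-yl)but-1-en-1-yl]-7-methoxy-2,2-dimethyl-2H-chromene
Conditions: [Cp*RhCl2]2 (cat.), CsOAc (cat.), MeOH, rt, sealed vessel, 22 in excess as a cold MeOH solution
Reagents that add atoms: none
Why: Acetate-assisted ortho C–H rhodation of the N-aryloxyacetamide should give a five-membered rhodacycle that inserts the strained C=C bond of 22; the cyclopropyl-rhodium so formed opens by β-carbon elimination with release of the ring strain (about 54 kcal/mol) to a rhodium-bound Ar–CH=CH–C(CH3)2 unit, and C–O bond formation at the tertiary carbon with cleavage of the N–O bond (the internal oxidant) closes the pyran and releases acetamide. The closest known reaction type is the trivalent-rhodium-catalysed C–H activation/transannulation of N-phenoxyacetamides with 3,3-disubstituted cyclopropenes to 2,2-disubstituted 2H-chromenes, a redox-neutral [3+3] annulation. Ring D is closed in the last elementary step by intramolecular O1–C2 bond formation onto the tertiary terminus of the allyl-rhodium unit (a six-membered C–O reductive elimination, formally 6-endo with respect to the allyl unit), after the C4a–C4 bond has been made intermolecularly. No new stereocentre is formed, the new C3=C4 bond is held cis by the ring, and the benzylic (S) centre should not be touched by CsOAc in MeOH at room temperature. The step needs site selectivity between the two C–H bonds ortho to the ONHAc group, secured because C8–H lies between the ONHAc and OMe groups whereas C4a–H is flanked only by C5–H, and it needs chemoselectivity for the cyclopropene over the two internal alkenes, secured by ring strain; because 22 is symmetric, only its C(CH3)2 carbon can end up on oxygen.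

**Compound list**

1 | 4-bromo-3-methoxyphenol | COc1cc(O)ccc1Br | starting material
2 | 3-chloro-3-methylbut-1-yne | CC(C)(Cl)C#C | starting material
3 | 1-bromo-2-methoxy-4-[(2-methylbut-3-yn-2-yl)oxy]benzene | COc1cc(OC(C)(C)C#C)ccc1Br | intermediate
4 | 4-bromo-3-methoxy-6-(3-methylbuta-1,2-dien-1-yl)cyclohexa-2,4-dien-1-one (allenyl dienone, racemic) | O=C1C=C(OC)C(Br)=CC1C=C=C(C)C | intermediate
5 | (6Z)-4-bromo-3-methoxy-6-(3-methylbut-2-en-1-ylidene)cyclohexa-2,4-dien-1-one (o-quinone methide) | O=C1C=C(OC)C(Br)=C/C1=C/C=C(C)C | intermediate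
6 | 6-bromo-7-methoxy-2,2-dimethyl-2H-chromene | COc1cc2OC(C)(C)C=Cc2cc1Br | intermediate
7 | but-3-en-2-one | CC(=O)C=C | starting material
8 | (3E)-4-(7-methoxy-2,2-dimethyl-2H-chromen-6-yl)but-3-en-2-one | COc1cc2OC(C)(C)C=Cc2cc1/C=C/C(C)=O | intermediate
9 | (2R,3E)-4-(7-methoxy-2,2-dimethyl-2H-chromen-6-yl)but-3-en-2-ol | COc1cc2OC(C)(C)C=Cc2cc1/C=C/[C@@H](C)O | intermediate
10 | methyl (2R,3E)-4-(7-methoxy-2,2-dimethyl-2H-chromen-6-yl)but-3-en-2-yl carbonate | COc1cc2OC(C)(C)C=Cc2cc1/C=C/[C@@H](C)OC(=O)OC | intermediate
11 | (4-bromo-3-methoxyphenoxy)tri(propan-2-yl)silane | COc1cc(O[Si](C(C)C)(C(C)C)C(C)C)ccc1Br | intermediate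
12 | {2-methoxy-4-[tri(propan-2-yl)silyloxy]phenyl}lithium | [Li]c1ccc(O[Si](C(C)C)(C(C)C)C(C)C)cc1OC | intermediate
13 | lithium {2-methoxy-4-[tri(propan-2-yl)silyloxy]phenyl}tri(propan-2-yloxy)borate | [Li+].CC(C)O[B-](OC(C)C)(OC(C)C)c1ccc(O[Si](C(C)C)(C(C)C)C(C)C)cc1OC | intermediate
14 | {2-methoxy-4-[tri(propan-2-yl)silyloxy]phenyl}boronic acid | COc1cc(O[Si](C(C)C)(C(C)C)C(C)C)ccc1B(O)O | intermediate
15 | {3-methoxy-4-[(2S,3E)-4-(7-methoxy-2,2-dimethyl-2H-chromen-6-yl)but-3-en-2-yl]phenoxy}tri(propan-2-yl)silane | COc1cc2OC(C)(C)C=Cc2cc1/C=C/[C@H](C)c1ccc(O[Si](C(C)C)(C(C)C)C(C)C)cc1OC | intermediate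
16 | 3-methoxy-4-[(2S,3E)-4-(7-methoxy-2,2-dimethyl-2H-chromen-6-yl)but-3-en-2-yl]phenol | COc1cc2OC(C)(C)C=Cc2cc1/C=C/[C@H](C)c1ccc(O)cc1OC | intermediate
17 | O-{3-methoxy-4-[(2S,3E)-4-(7-methoxy-2,2-dimethyl-2H-chromen-6-yl)but-3-en-2-yl]phenyl}hydroxylamine | COc1cc2OC(C)(C)C=Cc2cc1/C=C/[C@H](C)c1ccc(ON)cc1OC | intermediate
18 | N-{3-methoxy-4-[(2S,3E)-4-(7-methoxy-2,2-dimethyl-2H-chromen-6-yl)but-3-en-2-yl]phenoxy}acetamide | COc1cc2OC(C)(C)C=Cc2cc1/C=C/[C@H](C)c1ccc(ONC(C)=O)cc1OC | intermediate
19 | 3-methylbut-2-enal | CC(C)=CC=O | starting material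
20 | 4-methyl-N'-[(1E)-3-methylbut-2-en-1-ylidene]benzenesulfonohydrazide | CC(C)=C/C=N/NS(=O)(=O)c1ccc(C)cc1 | intermediate
21 | 1-diazo-3-methylbut-2-ene | CC(C)=CC=[N+]=[N-] | intermediate
22 | 3,3-dimethylcyclopropene | CC1(C)C=C1 | intermediate
23 | 6-[(1E,3S)-3-(7-methoxy-2,2-dimethyl-2H-chromen-6-yl)but-1-en-1-yl]-7-methoxy-2,2-dimethyl-2H-chromene | COc1cc2c(cc1/C=C/[C@H](C)c1cc3c(cc1OC)OC(C)(C)C=C3)C=CC(C)(C)O2 | target

**Step count and risks**

Total steps: 13. Longest linear sequence: 9 steps (steps 1, 2, 3, 4, 5, 8, 9, 10, 13, from compound 1).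

Steps most likely to fail:

1. Step 13. The ortho C–H rhodation of the electron-rich, hindered arene may be slow or may lose site selectivity, the N–O bond may be cleaved before annulation, and the volatile cyclopropene may escape or oligomerise before it inserts. The fallback sets out from phenol 16 and comes back at target 23. O-alkylation of 16 with chloride 2 (K2CO3, KI cat., acetone, reflux) should give the aryl 1,1-dimethylpropargyl ether F1. Monovalent-gold-catalysed 6-endo-dig hydroarylation (Ph3PAuNTf2 cat., CH2Cl2, rt) at the open ortho carbon para to the methoxy group should then close ring D to 23.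

2. Step 8. The electron-rich allylic carbonate may ionise outside the palladium cycle, or the π-allylpalladium intermediate may be displaced by a second zerovalent palladium, either of which would erode the configuration. The aryl group may also be delivered to the wrong allyl terminus, and β-hydride elimination to a diene may compete. The fallback sets out from boronic acid 14 and bromide 6 and comes back at 15. Hayashi–Miyaura 1,4-addition of 14 to ethyl (E)-but-2-enoate ([Rh(acac)(C2H4)2] cat., the BINAP enantiomer that delivers the 3S product, dioxane–H2O, 100 °C) should give ethyl (3S)-3-{2-methoxy-4-[tri(propan-2-yl)silyloxy]phenyl}butanoate F2. Partial reduction (i-Bu2AlH, CH2Cl2, −78 °C) should give (3S)-3-{2-methoxy-4-[tri(propan-2-yl)silyloxy]phenyl}butanal F3, whose stereocentre is β to the carbonyl and out of reach of enolisation. Bromine–lithium exchange on 6 (n-BuLi, THF, −78 °C) should give (7-methoxy-2,2-dimethyl-2H-chromen-6-yl)lithium F4, and its addition to F3 should give the benzylic carbinol (3S)-1-(7-methoxy-2,2-dimethyl-2H-chromen-6-yl)-3-{2-methoxy-4-[tri(propan-2-yl)silyloxy]phenyl}butan-1-ol F5 as both epimers at the carbinol carbon. Mesylation (MsCl, Et3N, CH2Cl2, 0 °C) should give the benzylic methanesulfonate F6, and elimination with DBU, which can only run towards the CH2 group, should give the E styrene 15.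

3. Step 10. Nitrogen transfer to the phenoxide oxygen may be outrun by C-amination or by oxidation of the electron-rich phenoxide, and the free aryloxyamine may decompose before it is acylated. The fallback sets out from phenol 16 and comes back at aryloxyamine 17, building the aryl–O–N unit by C–O coupling. Triflation (PhNTf2, Et3N, CH2Cl2) should give the aryl trifluoromethanesulfonate F7. Palladium-catalysed borylation (Pd(OAc)2/XPhos cat., B2(OH)4, KOAc, EtOH, 80 °C) should give the arylboronic acid F8. Chan–Lam coupling with N-hydroxyphthalimide (CuCl, pyridine, 4 Å molecular sieves, air, 1,2-dichloroethane, rt) should give the N-aryloxyphthalimide F9. Hydrazinolysis (N2H4·H2O, CHCl3–MeOH, rt) should give 17, which is acetylated as in step 10 to 18.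

**Further compounds**

F1 | step 13 | 2-methoxy-1-[(2S,3E)-4-(7-methoxy-2,2-dimethyl-2H-chromen-6-yl)but-3-en-2-yl]-4-[(2-methylbut-3-yn-2-yl)oxy]benzene | COc1cc2OC(C)(C)C=Cc2cc1/C=C/[C@H](C)c1ccc(OC(C)(C)C#C)cc1OC
F2 | step 8 | ethyl (3S)-3-{2-methoxy-4-[tri(propan-2-yl)silyloxy]phenyl}butanoate | CCOC(=O)C[C@H](C)c1ccc(O[Si](C(C)C)(C(C)C)C(C)C)cc1OC
F3 | step 8 | (3S)-3-{2-methoxy-4-[tri(propan-2-yl)silyloxy]phenyl}butanal | O=CC[C@H](C)c1ccc(O[Si](C(C)C)(C(C)C)C(C)C)cc1OC
F4 | step 8 | (7-methoxy-2,2-dimethyl-2H-chromen-6-yl)lithium | COc1cc2OC(C)(C)C=Cc2cc1[Li]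
F5 | step 8 | (3S)-1-(7-methoxy-2,2-dimethyl-2H-chromen-6-yl)-3-{2-methoxy-4-[tri(propan-2-yl)silyloxy]phenyl}butan-1-ol (both epimers at C1) | COc1cc2OC(C)(C)C=Cc2cc1C(O)C[C@H](C)c1ccc(O[Si](C(C)C)(C(C)C)C(C)C)cc1OC
F6 | step 8 | (3S)-1-(7-methoxy-2,2-dimethyl-2H-chromen-6-yl)-3-{2-methoxy-4-[tri(propan-2-yl)silyloxy]phenyl}butyl methanesulfonate (both epimers at C1) | COc1cc2OC(C)(C)C=Cc2cc1C(OS(C)(=O)=O)C[C@H](C)c1ccc(O[Si](C(C)C)(C(C)C)C(C)C)cc1OC
F7 | step 10 | 3-methoxy-4-[(2S,3E)-4-(7-methoxy-2,2-dimethyl-2H-chromen-6-yl)but-3-en-2-yl]phenyl trifluoromethanesulfonate | COc1cc2OC(C)(C)C=Cc2cc1/C=C/[C@H](C)c1ccc(OS(=O)(=O)C(F)(F)F)cc1OC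
F8 | step 10 | {3-methoxy-4-[(2S,3E)-4-(7-methoxy-2,2-dimethyl-2H-chromen-6-yl)but-3-en-2-yl]phenyl}boronic acid | COc1cc2OC(C)(C)C=Cc2cc1/C=C/[C@H](C)c1ccc(B(O)O)cc1OC
F9 | step 10 | 2-{3-methoxy-4-[(2S,3E)-4-(7-methoxy-2,2-dimethyl-2H-chromen-6-yl)but-3-en-2-yl]phenoxy}isoindoline-1,3-dione | COc1cc2OC(C)(C)C=Cc2cc1/C=C/[C@H](C)c1ccc(ON3C(=O)c4ccccc4C3=O)cc1OC
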